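**Plan**

- Retrosynthesis (labdane numbering): the 13(16),14-diene goes back to a C13 terminal alkyne (enyne metathesis with ethylene), the 6,8-diol to a trans-fused 7,8-epoxy-6-ketone, and ring B is then cut at C5–C6 and C9–C10 in one [4+2] disconnection.
- Enabling feature: O18 on C4 and the oxygenated C6 both flank the ring-fusion carbon C5, so a temporary O18–Si(iPr)2–C6 bridge (1-oxa-2-silacyclohexane C4–C18–O–Si–C6–C5) can hold a (1E,3E)-dienylsilane (C6–C9) over the C5=C10 bond of a ring A enal. C20 is carried as the activating CHO.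
- Forward: ring A is made first from 3-methylcyclohex-2-enone; one intramolecular Diels–Alder step closes ring B and the tether ring; the helpers are removed (CHO → CH3, C6–Si → C6–O); ring B is adjusted; the side-chain diene is made last.
- Stereochemistry: C4 from a Cu-catalysed asymmetric conjugate addition; C10 and C9 from the tethered endo cycloaddition; C5 by epimerization through the 6-ketone; C8 by epoxidation anti to the axial methyl groups; C6 by thermodynamically controlled ketone reduction.

Key step: step 7

Remark: labdane numbering is used for all decalin compounds (C18 = oxygenated carbon on C4; C19, C17, C20 = one-carbon groups on C4, C8, C10; "syn/anti" = same/opposite face as C20); in every bicyclic compound C18 is anti and the C9 chain syn to C20; in step 1 the ligand antipode that gives the (S)-centre is assumed to be identified by a screening run.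

Step 1
Reactants: 1 3-methylcyclohex-2-en-1-one; 2 (chloromethyl)(isopropoxy)dimethylsilane
Product: 5 (S)-3-{[isopropoxy(dimethyl)silyl]methyl}-3-methylcyclohex-1-en-1-yl trifluoromethanesulfonate, via Grignard reagent 3 (not isolated), via magnesium enolate 4 (not isolated)
Conditions: Mg, THF (2 → 3); 1, Cu(OTf)2 (3 mol%), 1-mesityl-3-(1-hydroxy-4-methylpentan-2-yl)-4,5-dihydroimidazolium hexafluorophosphate (carbene ligand precursor, 4 mol%, enantiomer chosen for the (S)-centre of 5), Et2O, −30 °C; then the pyridyl triflimide, DMPU, THF, −30 → 25 °C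
Reagents that add atoms: magnesium, [Mg] (stays only in 3 and 4); N-(5-chloropyridin-2-yl)-1,1,1-trifluoro-N-[(trifluoromethyl)sulfonyl]methanesulfonamide, Clc1ccc(nc1)N(S(=O)(=O)C(F)(F)F)S(=O)(=O)C(F)(F)F
Why: Copper-catalysed asymmetric conjugate addition of the α-silyl Grignard reagent to the β-methyl enone should create the quaternary C4 centre under ligand control, and O-sulfonylation of the regiodefined enolate fixes the double bond at C5=C10.

Step 2
Reactants: 5 (S)-3-{[isopropoxy(dimethyl)silyl]methyl}-3-methylcyclohex-1-en-1-yl trifluoromethanesulfonate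
Product: 6 (S)-3-(hydroxymethyl)-3-methylcyclohex-1-en-1-yl trifluoromethanesulfonate
Conditions: 30% H2O2, KF, KHCO3, THF/MeOH, 25 °C
Reagents that add atoms: hydrogen peroxide, OO
Why: Tamao–Fleming oxidation should convert the alkoxy-activated C–Si bond into C18–OH without touching the vinyl triflate or the quaternary centre.

Step 3
Reactants: 6 (S)-3-(hydroxymethyl)-3-methylcyclohex-1-en-1-yl trifluoromethanesulfonate
Product: 7 (S)-3-(hydroxymethyl)-3-methylcyclohex-1-ene-1-carbaldehyde
Conditions: Pd(PPh3)4 (5 mol%), CO (1 atm), Bu3SnH (slow addition), LiCl, THF, 50 °C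
Reagents that add atoms: carbon monoxide, [C-]#[O+]
Why: Palladium-catalysed reductive carbonylation (formylation) of the vinyl triflate by oxidative addition, CO insertion and hydride transfer from tin should give the enal, with lactonization excluded because C18 and the acyl group are trans across C5=C10.

Step 4
Reactants: 8 (E)-3-methylpent-2-en-4-yn-1-ol
Product: 9 (E)-5-bromo-3-methylpent-3-en-1-yne
Conditions: CBr4, PPh3, CH2Cl2, 0 °C
Reagents that add atoms: carbon tetrabromide, BrC(Br)(Br)Br
Why: The Appel reaction should replace the primary allylic hydroxyl by bromide under neutral conditions that leave the (E)-alkene and the alkyne untouched.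

Step 5
Reactants: 9 (E)-5-bromo-3-methylpent-3-en-1-yne; 10 trimethyl(prop-1-yn-1-yl)silane
Product: 12 (E)-trimethyl(6-methyloct-5-ene-1,7-diyn-1-yl)silane, via propargyllithium reagent 11 (not isolated)
Conditions: 10, n-BuLi, THF, −78 → −20 °C (gives 11, 2.2 equiv); then 9, −78 °C; aqueous NH4Cl (the first equivalent of 11 is held as the acetylide of 9 until the quench)
Reagents that add atoms: n-butyllithium, [Li]CCCC (its lithium stays only in 11)
Why: SN2 alkylation of the primary allylic bromide at the propargylic carbon of the lithium reagent should give the 1,5-enyne with the (E)-alkene retained.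

Step 6
Reactants: 12 (E)-trimethyl(6-methyloct-5-ene-1,7-diyn-1-yl)silane; 7 (S)-3-(hydroxymethyl)-3-methylcyclohex-1-ene-1-carbaldehyde
Product: 14 (S)-3-{[(diisopropyl{(1E,3E)-3-methyl-8-(trimethylsilyl)octa-1,3-dien-7-yn-1-yl}silyl)oxy]methyl}-3-methylcyclohex-1-ene-1-carbaldehyde, via dienylchlorosilane 13 (not isolated)
Conditions: 12 (1.1 equiv), HSi(iPr)2Cl, Pt2[(CH2=CHSiMe2)2O]3 (1 mol%), P(t-Bu)3, THF, 25 → 50 °C; then 7, imidazole, CH2Cl2, 0 → 25 °C
Reagents that add atoms: chlorodiisopropylsilane, CC(C)[SiH](Cl)C(C)C
Why: Platinum-catalysed syn-hydrosilylation of the terminal alkyne should give the (E)-vinylsilane (β-adduct) with the silylated alkyne inert, and the resulting chlorosilane silylates the neopentyl alcohol of 7 (silyl ether formation).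

Step 7
Reactants: 14 (S)-3-{[(diisopropyl{(1E,3E)-3-methyl-8-(trimethylsilyl)octa-1,3-dien-7-yn-1-yl}silyl)oxy]methyl}-3-methylcyclohex-1-ene-1-carbaldehyde
Product: 15 cis-fused cycloadduct: 14-(trimethylsilyl)-15,16-dinorlabd-7-en-13-yn-20-al in which O18 and C6 are bridged by Si(iPr)2 (H5 syn to C20; C6–Si syn to C20)
Conditions: Me2AlCl (0.3 equiv), CH2Cl2 (0.01 M), −40 → 0 °C
Reagents that add atoms: none
Why: The Lewis-acid-complexed enal (C5=C10–C20=O) and the tethered (1E,3E)-dienylsilane should combine in a concerted, asynchronous [4+2] cycloaddition that forms C5–C6 and C9–C10 together; the closest known reaction type is the temporary-silicon-tethered intramolecular Diels–Alder reaction of dienylsilyl ethers. Ring B is closed by the cycloaddition itself (six-membered carbocycle with the new C7=C8 bond), and the 1-oxa-2-silacyclohexane ring C4–C18–O–Si–C6–C5 is closed in the fused mode, in which the tethered diene terminus C6 bonds to the nearer dienophile carbon C5. C10 is set by the tether, which can reach only the face of C5=C10 that carries C18, so C9 adds syn to C18 and C20 ends anti to C18; C5 is formed cis (H5 syn to C20) by the suprafacial addition and is corrected in step 11. C9 is set by the (E)-C8=C9 geometry together with the aldehyde-endo transition state (side chain syn to C20), and C6 by the (E)-vinylsilane geometry (Si syn to C20; this centre is reset later). The step needs regioselectivity (C6 to C5 and not to C10), secured because the four-atom tether closes a six-membered ring only in the fused mode, and endo selectivity, expected from Lewis acid complexation of the CHO group and from the unstrained trans junction between the tether ring and ring B in that transition state.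

Step 8
Reactants: 15 cis-fused cycloadduct aldehyde
Product: 17 C20-methyl analogue of 15: 14-(trimethylsilyl)-15,16-dinorlabd-7-en-13-yne in which O18 and C6 are bridged by Si(iPr)2 (same configuration), via tosylhydrazone 16 (not isolated)
Conditions: TsNHNH2, THF, 25 °C; then catecholborane, CHCl3, 0 °C; then NaOAc·3H2O, 60 °C
Reagents that add atoms: 4-methylbenzenesulfonohydrazide, Cc1ccc(cc1)S(=O)(=O)NN (its atoms stay only in 16)
Why: Hydride reduction of the tosylhydrazone followed by acetate-induced loss of sulfinate and N2 (a mild Wolff–Kishner-type deoxygenation) should turn the angular aldehyde into the C20 methyl group without affecting any stereocentre.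

Step 9
Reactants: 17 silicon-bridged 14-(trimethylsilyl)-15,16-dinorlabd-7-en-13-yne
Product: 18 cis-fused 15,16-dinorlabd-7-en-13-yne-6,18-diol (H5 and 6-OH syn to C20)
Conditions: 30% H2O2, KF, KHCO3, THF/MeOH, 45 °C
Reagents that add atoms: hydrogen peroxide, OO
Why: Tamao–Fleming oxidation of the alkoxysilane should excise the tether with retention at C6 (carbon migrates from silicon to oxygen), while fluoride in methanol removes the alkynyl trimethylsilyl group.

Step 10
Reactants: 18 cis-fused 15,16-dinorlabd-7-en-13-yne-6,18-diol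
Product: 19 cis-fused 18-hydroxy-15,16-dinorlabd-7-en-13-yn-6-one (H5 syn to C20)
Conditions: MnO2 (activated, excess), CH2Cl2, 25 °C
Reagents that add atoms: none
Why: Allylic oxidation with MnO2 should convert only the allylic C6 alcohol into the enone and leave the saturated primary C18 alcohol and the alkyne alone.

Step 11
Reactants: 19 cis-fused 18-hydroxy-15,16-dinorlabd-7-en-13-yn-6-one
Product: 20 trans-fused 18-hydroxy-15,16-dinorlabd-7-en-13-yn-6-one (H5 anti to C20)
Conditions: K2CO3, MeOH, 25 → 40 °C
Reagents that add atoms: none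
Why: Base-catalysed enolization toward C5 (the only α′ position) followed by protonation anti to the C19 and C20 methyl groups should equilibrate the cis-fused enone to the more stable trans-fused isomer (thermodynamic epimerization).

Step 12
Reactants: 20 trans-fused 18-hydroxy-15,16-dinorlabd-7-en-13-yn-6-one
Product: 21 trans-fused 7,8-epoxy-18-hydroxy-15,16-dinorlabd-13-yn-6-one (epoxide oxygen anti to C20)
Conditions: 30% H2O2, NaOH (aq), MeOH, 0 → 25 °C
Reagents that add atoms: hydrogen peroxide, OO
Why: In this Weitz–Scheffer nucleophilic epoxidation the hydroperoxide should add to C8 on the face anti to the axial C20 and C19 methyl groups, so C7 and C8 are set with the epoxide anti to C20.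

Step 13
Reactants: 21 trans-fused 7,8-epoxy-18-hydroxy-15,16-dinorlabd-13-yn-6-one
Product: 23 trans-fused 15,16-dinorlabd-13-yne-6,8,18-triol (6-OH and 8-OH anti to C20), via hydroxy ketone 22 (not isolated)
Conditions: SmI2 (2.2 equiv), THF/MeOH, −78 °C; then SmI2 (4 equiv), H2O, Et3N, 0 °C
Reagents that add atoms: none
Why: SmI2 should first cleave the C7–O bond of the α,β-epoxy ketone (C8–O retained) and then, with water and amine, reduce the ketone through a ketyl whose carbon protonation gives the equatorial 6-alcohol, since the axial epimer would be 1,3-diaxial to C19 and C20 (single-electron reduction under thermodynamic control).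

Step 14
Reactants: 23 trans-fused 15,16-dinorlabd-13-yne-6,8,18-triol
Product: 24 6,8-dihydroxy-15,16-dinorlabd-13-yn-18-yl acetate
Conditions: Ac2O (1.1 equiv), pyridine, CH2Cl2, −20 → 0 °C
Reagents that add atoms: acetic anhydride, CC(=O)OC(C)=O
Why: Kinetically controlled esterification should acylate the primary C18 hydroxyl in preference to the hindered secondary and tertiary hydroxyls.

Step 15
Reactants: 24 6,8-dihydroxy-15,16-dinorlabd-13-yn-18-yl acetate
Product: 25 (4S,5S,6R,8S,9S,10R)-6,8-dihydroxylabda-13(16),14-dien-18-yl acetate (target)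
Conditions: ethylene (1 atm), second-generation Grubbs catalyst RuCl2(=CHPh)(H2IMes)(PCy3) (5 mol%), CH2Cl2, 40 °C
Reagents that add atoms: ethylene, C=C
Why: Ruthenium-carbene-catalysed cross enyne metathesis with ethylene should convert the terminal alkyne into the 2-substituted 1,3-butadiene and tolerates the free hydroxyls and the acetate.

**Compound list**

1 | 3-methylcyclohex-2-en-1-one | CC1=CC(=O)CCC1 | starting material
2 | (chloromethyl)(isopropoxy)dimethylsilane | CC(C)O[Si](C)(C)CCl | starting material
3 | {[isopropoxy(dimethyl)silyl]methyl}magnesium chloride | CC(C)O[Si](C)(C)C[Mg]Cl | intermediate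
4 | chloromagnesium (S)-3-{[isopropoxy(dimethyl)silyl]methyl}-3-methylcyclohex-1-en-1-olate | CC(C)O[Si](C)(C)C[C@]1(C)C=C(O[Mg]Cl)CCC1 | intermediate
5 | (S)-3-{[isopropoxy(dimethyl)silyl]methyl}-3-methylcyclohex-1-en-1-yl trifluoromethanesulfonate | CC(C)O[Si](C)(C)C[C@]1(C)C=C(OS(=O)(=O)C(F)(F)F)CCC1 | intermediate
6 | (S)-3-(hydroxymethyl)-3-methylcyclohex-1-en-1-yl trifluoromethanesulfonate | OC[C@]1(C)C=C(OS(=O)(=O)C(F)(F)F)CCC1 | intermediate
7 | (S)-3-(hydroxymethyl)-3-methylcyclohex-1-ene-1-carbaldehyde | OC[C@]1(C)C=C(C=O)CCC1 | intermediate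
8 | (E)-3-methylpent-2-en-4-yn-1-ol | C#C/C(C)=C/CO | starting material
9 | (E)-5-bromo-3-methylpent-3-en-1-yne | C#C/C(C)=C/CBr | intermediate
10 | trimethyl(prop-1-yn-1-yl)silane | CC#C[Si](C)(C)C | starting material
11 | [3-(trimethylsilyl)prop-2-yn-1-yl]lithium | [Li]CC#C[Si](C)(C)C | intermediate
12 | (E)-trimethyl(6-methyloct-5-ene-1,7-diyn-1-yl)silane | C#C/C(C)=C/CCC#C[Si](C)(C)C | intermediate
13 | chloro(diisopropyl)[(1E,3E)-3-methyl-8-(trimethylsilyl)octa-1,3-dien-7-yn-1-yl]silane | CC(C)[Si](Cl)(C(C)C)/C=C/C(C)=C/CCC#C[Si](C)(C)C | intermediate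
14 | (S)-3-{[(diisopropyl{(1E,3E)-3-methyl-8-(trimethylsilyl)octa-1,3-dien-7-yn-1-yl}silyl)oxy]methyl}-3-methylcyclohex-1-ene-1-carbaldehyde | O=CC1=C[C@@](C)(CO[Si](C(C)C)(C(C)C)/C=C/C(C)=C/CCC#C[Si](C)(C)C)CCC1 | intermediate
15 | cis-fused cycloadduct: 14-(trimethylsilyl)-15,16-dinorlabd-7-en-13-yn-20-al with O18 and C6 bridged by Si(iPr)2 (H5 syn to C20; C6–Si syn; C9 chain syn; C18 anti) | O=C[C@@]12CCC[C@](C)(CO[Si]3(C(C)C)C(C)C)[C@@H]1[C@@H]3C=C(C)[C@H]2CCC#C[Si](C)(C)C | intermediate
16 | N-tosylhydrazone of 15 (same configuration) | Cc1ccc(cc1)S(=O)(=O)NN=C[C@@]12CCC[C@](C)(CO[Si]3(C(C)C)C(C)C)[C@@H]1[C@@H]3C=C(C)[C@H]2CCC#C[Si](C)(C)C | intermediate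
17 | 14-(trimethylsilyl)-15,16-dinorlabd-7-en-13-yne with O18 and C6 bridged by Si(iPr)2 (cis-fused: H5 syn to C20; C6–Si syn) | C[C@@]12CCC[C@](C)(CO[Si]3(C(C)C)C(C)C)[C@@H]1[C@@H]3C=C(C)[C@H]2CCC#C[Si](C)(C)C | intermediate
18 | cis-fused 15,16-dinorlabd-7-en-13-yne-6,18-diol (H5 and 6-OH syn to C20) | C[C@@]12CCC[C@](C)(CO)[C@@H]1[C@@H](O)C=C(C)[C@H]2CCC#C | intermediate
19 | cis-fused 18-hydroxy-15,16-dinorlabd-7-en-13-yn-6-one (H5 syn to C20) | C[C@@]12CCC[C@](C)(CO)[C@@H]1C(=O)C=C(C)[C@H]2CCC#C | intermediate
20 | trans-fused 18-hydroxy-15,16-dinorlabd-7-en-13-yn-6-one (H5 anti to C20) | C[C@@]12CCC[C@](C)(CO)[C@H]1C(=O)C=C(C)[C@H]2CCC#C | intermediate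
21 | trans-fused 7,8-epoxy-18-hydroxy-15,16-dinorlabd-13-yn-6-one (epoxide oxygen anti to C20) | C[C@@]12CCC[C@](C)(CO)[C@H]1C(=O)[C@@H]3O[C@]3(C)[C@H]2CCC#C | intermediate
22 | trans-fused 8,18-dihydroxy-15,16-dinorlabd-13-yn-6-one (8-OH anti to C20) | C[C@@]12CCC[C@](C)(CO)[C@H]1C(=O)C[C@](C)(O)[C@H]2CCC#C | intermediate
23 | trans-fused 15,16-dinorlabd-13-yne-6,8,18-triol (6-OH and 8-OH anti to C20) | C[C@@]12CCC[C@](C)(CO)[C@H]1[C@H](O)C[C@](C)(O)[C@H]2CCC#C | intermediate
24 | 6,8-dihydroxy-15,16-dinorlabd-13-yn-18-yl acetate (configuration as in 23) | C[C@@]12CCC[C@](C)(COC(C)=O)[C@H]1[C@H](O)C[C@](C)(O)[C@H]2CCC#C | intermediate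
25 | (4S,5S,6R,8S,9S,10R)-6,8-dihydroxylabda-13(16),14-dien-18-yl acetate | C=CC(=C)CC[C@H]1[C@]2(C)CCC[C@](C)(COC(C)=O)[C@H]2[C@H](O)C[C@]1(C)O | target

Total step count: 15. Longest linear sequence: 13 steps (steps 1–3 and 6–15).

**Steps most likely to fail**

1. Step 7. The cycloaddition may stall because C5 is flanked by the quaternary C4, or the Lewis acid may cleave the silyl ether link so that facial and regiochemical control are lost. Fallback: starting from 14, the aldehyde would be converted with 1,2-bis(trimethylsilyloxy)ethane and catalytic TMSOTf (CH2Cl2, −78 °C) into the 1,3-dioxolane of 14 F1. With the same catalyst this ionizes to a 2-alkoxyallyl cation, which should undergo an ionic Diels–Alder reaction at −78 to −40 °C to the cycloadduct dioxolane F2. Acetal hydrolysis (PPTS, wet acetone) would return aldehyde 15, where the route is rejoined.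

2. Step 11. Under base the γ-positions of the enone (C9–H and the C17 methyl) may be deprotonated in competition with the hindered C5–H, which would erode the C9 configuration or move the double bond out of conjugation. Fallback: starting from 19, the order of events would be changed. Weitz–Scheffer epoxidation of the cis-fused enone (H2O2, NaOH, MeOH; attack anti to C20 and the C9 chain) would give the cis-fused epoxy ketone F3, in which C5–H is the only enolizable hydrogen next to the carbonyl group. Continued exposure to base (K2CO3, MeOH) would then invert C5 alone and give 21, where the route is rejoined.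

3. Step 1. The α-silyl Grignard reagent may add with insufficient enantioselectivity. Fallback: starting from 1 and 2, the addition would be run without chiral ligand (CuBr·SMe2 cat., THF, −30 °C, same triflimide quench) to give the racemic silyl triflate F4, and Tamao–Fleming oxidation would give the racemic alcohol F5. A lipase-catalysed kinetic resolution (vinyl acetate, immobilized Candida antarctica lipase B, MTBE) would then separate the enantiomers: if the (R)-alcohol is acylated faster it is removed as the (R)-acetate F6 and the unreacted (S)-alcohol is 6, where the route is rejoined. With the opposite enzyme preference the acetate fraction would be methanolysed to 6.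

**Further compounds**

F1 | step 7 | (S)-2-[3-({[diisopropyl((1E,3E)-3-methyl-8-(trimethylsilyl)octa-1,3-dien-7-yn-1-yl)silyl]oxy}methyl)-3-methylcyclohex-1-en-1-yl]-1,3-dioxolane | C1COC(O1)C2=C[C@@](C)(CO[Si](C(C)C)(C(C)C)/C=C/C(C)=C/CCC#C[Si](C)(C)C)CCC2
F2 | step 7 | ethylene acetal of 15 (C20 as 1,3-dioxolan-2-yl; configuration as in 15) | C1COC(O1)[C@@]23CCC[C@](C)(CO[Si]4(C(C)C)C(C)C)[C@@H]2[C@@H]4C=C(C)[C@H]3CCC#C[Si](C)(C)C
F3 | step 11 | cis-fused 7,8-epoxy-18-hydroxy-15,16-dinorlabd-13-yn-6-one (H5 syn to C20; epoxide oxygen anti to C20) | C[C@@]12CCC[C@](C)(CO)[C@@H]1C(=O)[C@@H]3O[C@]3(C)[C@H]2CCC#C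
F4 | step 1 | rac-3-{[isopropoxy(dimethyl)silyl]methyl}-3-methylcyclohex-1-en-1-yl trifluoromethanesulfonate | CC(C)O[Si](C)(C)CC1(C)C=C(OS(=O)(=O)C(F)(F)F)CCC1
F5 | step 1 | rac-3-(hydroxymethyl)-3-methylcyclohex-1-en-1-yl trifluoromethanesulfonate | OCC1(C)C=C(OS(=O)(=O)C(F)(F)F)CCC1
F6 | step 1 | [(1R)-1-methyl-3-{[(trifluoromethyl)sulfonyl]oxy}cyclohex-2-en-1-yl]methyl acetate | CC(=O)OC[C@@]1(C)C=C(OS(=O)(=O)C(F)(F)F)CCC1
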